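A plateau with substrate still present tempts you to call it an equilibrium, and these readings alone do not forbid that. I commit to another reading of it.

| flask | left-handed substrate | right-handed substrate | partner | free catalyst | racemization catalyst | impurity | remark | time |
|---|---|---|---|---|---|---|---|---|
| theta | 0.020 M | 0.020 M | 0.044 M | 3 mM | 3.2 mM | 0.50 mM | run made earlier |  |
| zeta | 0.020 M | 0.020 M | 0.044 M | 3 mM | 3.2 mM | 0.79 mM | run made earlier |  |
| beta | 0.030 M | 0.030 M | 0.044 M | 3 mM | 3.2 mM | 0.36 mM | run made earlier |  |
| flask | 0.020 M | 0.020 M | 0.0440 M | 3.0 mM | 3.2 mM | 0.36 mM |  | 5.0 min |

- theta (time / min: left-handed substrate / %, right-handed substrate / %, left-handed product / %): 0.667: 38.9, 39.6, 21.1; 1.33: 36.4, 37.2, 25.8; 2.00: 36.0, 36.0, 27.2; 3.00: 36.9, 36.2, 27.4; 4.00: 36.5, 36.1, 27.4; 5.00: 36.5, 36.0, 28.0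
- zeta (time / min: left-handed substrate / %, right-handed substrate / %, left-handed product / %): 0.667: 39.1, 40.0, 21.3; 1.33: 36.8, 37.2, 26.0; 2.00: 36.9, 36.4, 27.1; 3.00: 36.4, 36.6, 28.0; 4.00: 36.2, 36.3, 27.2; 5.00: 35.9, 35.9, 27.6
- beta (time / min: left-handed substrate / %, right-handed substrate / %, left-handed product / %): 0.417: 40.8, 42.9, 15.8; 0.833: 38.6, 39.9, 21.4; 1.33: 37.6, 38.0, 23.9; 2.50: 37.7, 37.5, 24.9; 5.00: 37.9, 37.6, 24.3

(each reading ± 0.3 percentage points)

- free catalyst is single-handed; left-handed substrate and right-handed substrate are mirror images of each other, charged as a racemate, each of them at the stated concentration
- an excess is the difference of the two amounts in percent of their sum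
- an excess is below zero if the other one leads

- part of the left-handed substrate and right-handed substrate charged together that has reacted at 5.0 min
- excess of left-handed product over right-handed product in the product at 5.0 min
- excess of right-handed substrate over left-handed substrate among what is left of the two at 5.0 min

Suppose partner has two fates. It joins substrate at a rate proportional to substrate times partner, or it decays on its own at a rate proportional to partner. Take the two substrates as equal, as they read. Partner then cancels from the ratio of the two rates, and time drops out. So work with the fraction of substrate left, not the fraction made. If partner, the limiting reagent on this view, has reached zero at the plateau, its charge equals the substrate consumed plus a constant times minus the natural logarithm of the fraction left.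

Now read the last row of each table. Theta keeps 72.5 % of its substrate, which gives a constant of 103 mM. Zeta keeps 71.8 %, which gives 98.8 mM. Beta has more substrate and keeps 75.5 %, which gives 104 mM. Their mean, 102 mM, is the waste constant: the substrate concentration at which partner's two fates run equally fast.

This flask has theta's substrate and partner charges, with beta's impurity. Solving the balance with the waste constant leaves 72.4 %, so my reckoning has 27.6 % reacted.

The forecast gives 27.6 %, from 27 % to 28.2 %, with 100 % and 0 % for the two excesses, and I take those excesses over. Its ground differs from mine: “The plateau looks like equilibrium rather than catalyst death.” Yet the flask repeats theta's substrate and partner charges, and zeta, with more impurity than theta, keeps 71.8 % against theta's 72.5 %, so both views point to theta's plateau.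

The flask gives 27.6 % reacted, 98.8 % for the product excess and 0 % for the substrate excess.

    partner + free catalyst + left-handed substrate → free catalyst + left-handed product (k = 176 L² mol⁻² s⁻¹)
    partner + free catalyst + right-handed substrate → free catalyst + right-handed product (k = 0.970 L² mol⁻² s⁻¹)
    left-handed substrate + racemization catalyst ⇌ right-handed substrate + racemization catalyst, rate k3*[racemization catalyst]*[left-handed substrate] forward; the back reaction follows from the equilibrium constant (k = 31.6 L mol⁻¹ s⁻¹)
    partner → decomposed reagent (k = 0.0264 s⁻¹)
    racemization catalyst + impurity → spent catalyst (k = 3390 L mol⁻¹ s⁻¹)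

At the start of this flask, partner decays 2.5 times as fast as it forms left-handed product, and the waste constant over the substrate charge is 2.55. By 5.00 min partner stands at 0 % of its charge, less than the 72 % of left-handed substrate left. In a neighbour flask with more partner than this one, 56.1 % reacted, and the waste constant accounts for 106 mM of the 110 mM of partner charged.

The earlier runs and the new flask come from a simulation with constants of no real substance, noise included.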